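**Retrosynthetic overview**

1. The target is two identical, enolised 2,2,4,4-tetramethylcyclohexane-1,3,5-trione (syncarpic acid) rings, joined through their C-6 carbons to one CH(isobutyl) carbon. A mirror plane through that methine relates the rings, and in each ring the isolated C-3 ketone lies between the quaternary CMe2 carbons C-2 and C-4. This symmetry, together with the C(=O)–CMe2–C(=O) Claisen retron in each ring, makes the key step possible.
2. Key disconnection, made in both rings at once: the C-4(Me2)–C-3(=O) bond, giving an isopropyl-ketone enolate and a methyl ester, i.e. the acyclic tetraketo diester 7. The twofold Dieckmann closure mirrors the Claisen ring closure of polyketide triketo thioesters.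
3. 7 comes from bis(β-keto ester) 5 and isobutyryl chloride 6 by C-acylation at both CH2 groups. 5 comes from 3-isobutylglutaryl dichloride 2 and the enolate of methyl isobutyrate 3. C-3 of 3-isobutylglutaric acid 1 becomes the bridging methine, so every step is two-directional.
4. Ring order: no ring exists before the last step; both six-membered carbocycles form together in step 4.

Key step: step 4

Remark: the target has no stereocentre. All 1,3-dicarbonyl intermediates are drawn as keto tautomers and the target as the bis-enol shown. 3-Isobutylglutaric acid is taken as a purchasable starting material.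

Step 1
Reactants: 1 3-(2-methylpropyl)pentanedioic acid (3-isobutylglutaric acid)
Product: 2 3-(2-methylpropyl)pentanedioyl dichloride
Conditions: (COCl)2 (3 equiv), DMF (cat.), CH2Cl2, 0 °C to reflux; volatiles evaporated, crude used
Reagents that add atoms: oxalyl chloride, O=C(Cl)C(=O)Cl
Why: DMF-catalysed acid chloride formation (chloroiminium catalysis) with excess reagent should convert both carboxyl groups of the symmetric diacid, and no stereocentre is present or formed.

Step 2
Reactants: 2 3-(2-methylpropyl)pentanedioyl dichloride; 3 methyl 2-methylpropanoate (methyl isobutyrate)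
Product: 5 dimethyl 2,2,8,8-tetramethyl-5-(2-methylpropyl)-3,7-dioxononanedioate, via lithium enolate of methyl isobutyrate 4 (not isolated)
Conditions: 3 (4.4 equiv), LiN(iPr)2 (4.4 equiv), THF, −78 °C; 2 in THF added dropwise, −78 °C; aq NH4Cl
Reagents that add atoms: none
Why: Crossed Claisen-type C-acylation of a preformed ester lithium enolate by an acid chloride at both chain ends; slow addition of 2 into excess 4 at −78 °C should keep acylation faster than proton transfer, the new α-carbons are quaternary so the product cannot enolise between its carbonyl groups, and C-5 carries two identical arms and is not a stereocentre.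

Step 3
Reactants: 5 dimethyl 2,2,8,8-tetramethyl-5-(2-methylpropyl)-3,7-dioxononanedioate; 6 2-methylpropanoyl chloride (isobutyryl chloride)
Product: 7 dimethyl 2,2,8,8-tetramethyl-4,6-bis(2-methylpropanoyl)-5-(2-methylpropyl)-3,7-dioxononanedioate (mixture of diastereomers and keto/enol forms)
Conditions: 6 (2.6 equiv), MgBr2·OEt2 (5 equiv), iPr2NEt (6 equiv), CH2Cl2, rt; 1 M HCl wash
Reagents that add atoms: none
Why: Soft-enolisation C-acylation of a ketone (crossed Claisen-type 1,3-diketone synthesis): MgBr2 chelated by each β-keto ester unit lets the amine remove a proton from the only enolisable position (the C-4 and C-6 methylene groups), the bromomagnesium diketonate formed after C-acylation is protected from further acylation, and the new C-4/C-6 stereocentres form without control because they are erased in step 4.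

Step 4
Reactants: 7 dimethyl 2,2,8,8-tetramethyl-4,6-bis(2-methylpropanoyl)-5-(2-methylpropyl)-3,7-dioxononanedioate
Product: 10 watsonianone A, via tetralithium bis-dienolate 8 (not isolated), via trilithium monocyclised enolate 9 (not isolated)
Conditions: 7 added to LiN(iPr)2 (5.5 equiv), THF, −78 °C, then warmed to rt; 1 M HCl
Reagents that add atoms: none
Why: LiN(iPr)2 should remove first the acidic C–H between the two ketones of each half and then the isopropyl methine proton, so that each half becomes a 1,3-diketone dianion whose terminal CMe2 carbon attacks the neighbouring methyl ester and expels methoxide, once on each side (twofold Dieckmann condensation). The closest known reaction type is the Claisen cyclisation of β,δ-diketo esters through their dianions to cyclohexane-1,3,5-triones, i.e. terminal C-acylation of a 1,3-diketone dianion by an ester, here run in both directions of a symmetric chain. Each ring closes in the 6-(enolendo)-exo-trig mode (both enolate carbons end up in the ring, the ester C=O stays outside), helped by the gem-dimethyl groups on the tether. No stereocentre is created: the C-4/C-6 stereocentres of 7 become sp2 ring carbons and the bridging methine carries two identical rings, so no control element is needed. The step needs C- over O-cyclisation, enolisation only at the isopropyl methines and survival of the product under LiOMe; the dianion is far more nucleophilic at carbon than at oxygen and any enol lactone from O-attack should be reopened by LiOMe, all other carbonyl α-positions are quaternary CMe2 carbons without hydrogen, and the product leaves the equilibrium as a delocalised trione enolate that resists retro-Claisen cleavage. Adding 7 to excess base deprotonates both diacylmethines at once, which blocks retro-Michael loss of one arm, and the passage from a strongly basic dienolate to a stabilised enolate plus methoxide should make both closures irreversible.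

**Compound list**

1 | 3-(2-methylpropyl)pentanedioic acid (3-isobutylglutaric acid) | CC(C)CC(CC(=O)O)CC(=O)O | starting material
2 | 3-(2-methylpropyl)pentanedioyl dichloride | CC(C)CC(CC(=O)Cl)CC(=O)Cl | intermediate
3 | methyl 2-methylpropanoate (methyl isobutyrate) | CC(C)C(=O)OC | starting material
4 | lithium 1-methoxy-2-methylprop-1-en-1-olate (lithium enolate of 3) | CC(C)=C([O-])OC.[Li+] | intermediate
5 | dimethyl 2,2,8,8-tetramethyl-5-(2-methylpropyl)-3,7-dioxononanedioate | COC(=O)C(C)(C)C(=O)CC(CC(C)C)CC(=O)C(C)(C)C(=O)OC | intermediate
6 | 2-methylpropanoyl chloride (isobutyryl chloride) | CC(C)C(=O)Cl | starting material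
7 | dimethyl 2,2,8,8-tetramethyl-4,6-bis(2-methylpropanoyl)-5-(2-methylpropyl)-3,7-dioxononanedioate (C-4/C-6 configuration not controlled) | COC(=O)C(C)(C)C(=O)C(C(=O)C(C)C)C(CC(C)C)C(C(=O)C(C)C)C(=O)C(C)(C)C(=O)OC | intermediate
8 | tetralithium bis-dienolate of 7 (both diacylmethine and both isopropyl methine protons removed) | CC(C)CC(C(C([O-])=C(C)C)=C([O-])C(C)(C)C(=O)OC)C(C([O-])=C(C)C)=C([O-])C(C)(C)C(=O)OC.[Li+].[Li+].[Li+].[Li+] | intermediate
9 | trilithium salt with one trione ring closed and the second half still an open dienolate | CC(C)CC(C(C([O-])=C(C)C)=C([O-])C(C)(C)C(=O)OC)C1=C([O-])C(C)(C)C(=O)C(C)(C)C1=O.[Li+].[Li+].[Li+] | intermediate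
10 | watsonianone A | CC(C)CC(C1=C(O)C(C)(C)C(=O)C(C)(C)C1=O)C1=C(O)C(C)(C)C(=O)C(C)(C)C1=O | target

**Step count**

Total step count: 4. Longest linear sequence: 4 steps (1 → 2 → 5 → 7 → 10); 3 and 6 are purchased.

**Steps most likely to fail**

Step 4 (key step). What may go wrong: incomplete second deprotonation at the crowded isopropyl methines, ring closure through oxygen instead of carbon, or retro-Michael fragmentation of a partly deprotonated substrate, so that only one ring or none closes. Fallback: the same Claisen ring closure is moved to the monomer stage, where the carbon between the ketones is unsubstituted, and two finished rings are joined afterwards. It sets out from the lithium enolate 4 and comes back to the route at 10. Acylation of 4 with acetyl chloride (CC(=O)Cl; THF, −78 °C) should give methyl 2,2-dimethyl-3-oxobutanoate F1. Soft-enolisation C-acylation of its methyl ketone with 6 (MgBr2·OEt2, iPr2NEt, CH2Cl2, rt) should give methyl 2,2,6-trimethyl-3,5-dioxoheptanoate F2. Its dianion (LiN(iPr)2, 3 equiv, THF, −78 °C to rt, then 1 M HCl) should close by the same CMe2–C(=O) bond formation to syncarpic acid F3. Two equivalents of F3 and 3-methylbutanal (CC(C)CC=O; piperidine cat., CH2Cl2, rt) should condense by Knoevenagel reaction to 2,2,4,4-tetramethyl-6-(3-methylbutylidene)cyclohexane-1,3,5-trione F4, which should take up the second F3 by Michael addition in the same flask to give 10.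

Step 3. What may go wrong: O-acylation of the bromomagnesium enolate, loss of the acid chloride through ketene formation, or stalling after the first acylation because the second diacylmethine has to be built next to a crowded branch. Fallback: the 1,3-diketones are reached by aldol addition and oxidation instead of direct acylation. It sets out from 5 and comes back at 7. Twofold enolisation of 5 (LiN(iPr)2, 2.2 equiv, THF, −78 °C) and addition of 2-methylpropanal (CC(C)C=O) should give dimethyl 4,6-bis(1-hydroxy-2-methylpropyl)-2,2,8,8-tetramethyl-5-(2-methylpropyl)-3,7-dioxononanedioate F5 as a mixture of diastereomers. Dess–Martin oxidation (Dess–Martin periodinane, NaHCO3, CH2Cl2, rt) of both carbinols should then give 7.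

Step 2. What may go wrong: proton transfer from the first-formed keto ester to the ester enolate and dehydrochlorination of 2 to a ketene, leading to enol-lactone formation and oligomerisation instead of clean twofold acylation. Fallback: the order in which the two acyl groups are introduced is reversed, so that no ester enolate meets an acid chloride. It sets out from 2 and comes back at 7, bypassing 5. Treatment of 2 with MeNH(OMe)·HCl and pyridine (CH2Cl2, 0 °C) should give N,N'-dimethoxy-N,N'-dimethyl-3-(2-methylpropyl)pentanediamide F6. Addition of iPrMgCl (THF, 0 °C) should give 2,8-dimethyl-5-(2-methylpropyl)nonane-3,7-dione F7. Soft-enolisation C-acylation of F7 at its two methylene carbons, which are less hindered than the isopropyl methines, with purchased methyl 3-chloro-2,2-dimethyl-3-oxopropanoate (COC(=O)C(C)(C)C(=O)Cl; MgBr2·OEt2, iPr2NEt, CH2Cl2, rt) should give 7.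

Further compounds
F1 | step 4 | methyl 2,2-dimethyl-3-oxobutanoate | CC(=O)C(C)(C)C(=O)OC
F2 | step 4 | methyl 2,2,6-trimethyl-3,5-dioxoheptanoate | CC(C)C(=O)CC(=O)C(C)(C)C(=O)OC
F3 | step 4 | syncarpic acid (2,2,4,4-tetramethylcyclohexane-1,3,5-trione, drawn as its enol 3-hydroxy-4,4,6,6-tetramethylcyclohex-2-ene-1,5-dione) | OC1=CC(=O)C(C)(C)C(=O)C1(C)C
F4 | step 4 | 2,2,4,4-tetramethyl-6-(3-methylbutylidene)cyclohexane-1,3,5-trione | CC(C)CC=C1C(=O)C(C)(C)C(=O)C(C)(C)C1=O
F5 | step 3 | dimethyl 4,6-bis(1-hydroxy-2-methylpropyl)-2,2,8,8-tetramethyl-5-(2-methylpropyl)-3,7-dioxononanedioate (mixture of diastereomers) | COC(=O)C(C)(C)C(=O)C(C(O)C(C)C)C(CC(C)C)C(C(O)C(C)C)C(=O)C(C)(C)C(=O)OC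
F6 | step 2 | N,N'-dimethoxy-N,N'-dimethyl-3-(2-methylpropyl)pentanediamide | CC(C)CC(CC(=O)N(C)OC)CC(=O)N(C)OC
F7 | step 2 | 2,8-dimethyl-5-(2-methylpropyl)nonane-3,7-dione | CC(C)CC(CC(=O)C(C)C)CC(=O)C(C)C
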